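## Retrosynthetic overview

1. The pyran ring is closed last: fluoride frees the C1 hydroxymethyl group, which adds 6-endo (oxa-Michael) to the ynone and forms the O2–C3 bond.
2. The cyclohexenone ring comes from a one-carbon ring expansion of a 1-acetylcyclopent-2-enyl aroate: a ring carbon shifts from the carbinol carbon to the acetyl carbon and the aroyl group follows from oxygen to oxygen. This sets C7 and places the ester.
3. That aroate comes from Ru-catalysed addition of the free aryl acid to a tertiary propargylic alcohol, made by ethynyl Grignard addition to a 5-silyloxycyclopentenone.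
4. The cyclopentenone comes from (R)-4-silyloxycyclopent-2-enone (source of C6) by Baylis–Hillman hydroxymethylation, pentenynyl addition and oxidative 1,3-carbonyl transposition.
5. The aryl acid comes from methyl acetoacetate. Ring order: arene (separate branch), purchased five-membered ring, six-membered carbocycle by expansion, pyran last.

Assumption: (E)-pent-3-en-1-yne and enantiopure (R)-4-(tert-butyldimethylsilyloxy)cyclopent-2-en-1-one are taken as purchasable.

Abbreviations: TBS = tert-butyldimethylsilyl; Ts = p-toluenesulfonyl; OTf = trifluoromethanesulfonate.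

## Route

Step 1
Reactants: 1 methyl acetoacetate (two molecules)
Product: 2 methyl 2,4-dihydroxy-6-methylbenzoate (methyl orsellinate)
Conditions: NaH, THF, 0 °C; n-BuLi, −78 °C → rt → reflux; aq. HCl
Reagents that add atoms: none
Why: Claisen self-condensation of the acetoacetate dianion, then intramolecular aldol condensation and aromatisation, builds the orsellinate ring; no stereocentre.

Step 2
Reactants: 2 methyl 2,4-dihydroxy-6-methylbenzoate
Product: 4 methyl 2-methoxy-6-methyl-4-(tosyloxy)benzoate, via monotosylate 3 (not isolated)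
Conditions: TsCl (1.05 equiv), K2CO3, acetone, rt; then MeI (excess), reflux
Reagents that add atoms: p-toluenesulfonyl chloride Cc1ccc(cc1)S(Cl)(=O)=O; iodomethane CI
Why: The 4-OH is the more acidic, unchelated phenol (the 2-OH is hydrogen-bonded to the ester), so sulfonylation goes there first; forcing Williamson methylation then caps the 2-OH.

Step 3
Reactants: 4 methyl 2-methoxy-6-methyl-4-(tosyloxy)benzoate
Product: 5 4-hydroxy-2-methoxy-6-methylbenzoic acid
Conditions: KOH, DMSO/H2O, 90 °C; then cold aq. HCl to pH 3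
Reagents that add atoms: potassium hydroxide [K+].[OH-]
Why: Hot hydroxide cleaves the aryl sulfonate at sulfur and saponifies the hindered methyl ester in one operation; cold acidification avoids decarboxylation.

Step 4
Reactants: 6 (R)-4-(TBS-oxy)cyclopent-2-en-1-one; 7 formaldehyde (37% aqueous)
Product: 8 (R)-4-(TBS-oxy)-2-(hydroxymethyl)cyclopent-2-en-1-one
Conditions: n-Bu3P (10 mol%), CHCl3/MeOH, rt
Reagents that add atoms: none
Why: Morita–Baylis–Hillman reaction: the phosphine adds to the β-carbon and the α-carbanion (not β to the silyloxy group, so no elimination) adds to formaldehyde; C4 is untouched.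

Step 5
Reactants: 8 (R)-4-(TBS-oxy)-2-(hydroxymethyl)cyclopent-2-en-1-one
Product: 9 (R)-4-(TBS-oxy)-2-((TBS-oxy)methyl)cyclopent-2-en-1-one
Conditions: TBSCl, imidazole, CH2Cl2, 0 °C → rt
Reagents that add atoms: tert-butyldimethylsilyl chloride CC(C)(C)[Si](C)(C)Cl
Why: Standard silylation of a primary allylic alcohol, so that it survives the oxidation in step 7.

Step 6
Reactants: 9 (R)-4-(TBS-oxy)-2-((TBS-oxy)methyl)cyclopent-2-en-1-one; 10 (E)-pent-3-en-1-yne
Product: 12 (4R)-4-(TBS-oxy)-2-((TBS-oxy)methyl)-1-((E)-pent-3-en-1-yn-1-yl)cyclopent-2-en-1-ol (both C1 epimers), via lithium pentenynide 11 (not isolated)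
Conditions: 10, n-BuLi, THF, −78 °C; then 9, −78 °C; H2O quench
Reagents that add atoms: none
Why: 1,2-Addition of a lithium acetylide to the enone carbonyl is fast at −78 °C and outruns enolisation; the new carbinol centre is irrelevant because it becomes sp2 in step 7.

Step 7
Reactants: 12 (4R)-4-(TBS-oxy)-2-((TBS-oxy)methyl)-1-((E)-pent-3-en-1-yn-1-yl)cyclopent-2-en-1-ol
Product: 13 (R)-5-(TBS-oxy)-2-((TBS-oxy)methyl)-3-((E)-pent-3-en-1-yn-1-yl)cyclopent-2-en-1-one
Conditions: pyridinium chlorochromate [C5H5NH][CrO3Cl], NaOAc, 4 Å MS, CH2Cl2, rt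
Reagents that add atoms: pyridinium chlorochromate [O-][Cr](=O)(=O)Cl.c1cc[nH+]cc1
Why: Babler–Dauben oxidative 1,3-transposition: the tertiary allylic chromate ester shifts [3,3] to the secondary allylic position and is oxidised, placing the carbonyl next to the silyloxy carbon; acetate buffering protects the silyl ethers and the α-stereocentre.

Step 8
Reactants: 13 (R)-5-(TBS-oxy)-2-((TBS-oxy)methyl)-3-((E)-pent-3-en-1-yn-1-yl)cyclopent-2-en-1-one; 14 ethynylmagnesium bromide
Product: 15 (1S,5R)-5-(TBS-oxy)-2-((TBS-oxy)methyl)-1-ethynyl-3-((E)-pent-3-en-1-yn-1-yl)cyclopent-2-en-1-ol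
Conditions: HC≡CMgBr, THF, −78 → −20 °C; H2O quench
Reagents that add atoms: none
Why: 1,2-Grignard addition to the enone carbonyl occurs anti to the adjacent silyloxy group (Felkin–Anh and steric control), so the new hydroxyl is cis to OTBS and C1 is S.

Step 9
Reactants: 15 (1S,5R)-5-(TBS-oxy)-2-((TBS-oxy)methyl)-1-ethynyl-3-((E)-pent-3-en-1-yn-1-yl)cyclopent-2-en-1-ol; 5 4-hydroxy-2-methoxy-6-methylbenzoic acid
Product: 17 (1S,5R)-1-acetyl-5-(TBS-oxy)-2-((TBS-oxy)methyl)-3-((E)-pent-3-en-1-yn-1-yl)cyclopent-2-en-1-yl 4-hydroxy-2-methoxy-6-methylbenzoate, via hydroxy enol ester 16 (not isolated)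
Conditions: [RuCl2(p-cymene)]2 (2.5 mol%), P(2-furyl)3 (5 mol%), Na2CO3 (5 mol%), toluene, 60 → 80 °C
Reagents that add atoms: none
Why: Ru-catalysed Markovnikov hydro-acyloxylation of the terminal alkyne of a tertiary propargylic alcohol, followed by O-to-O acyl shift (2-oxoalkyl ester synthesis), puts the hindered aroyl group on the tertiary oxygen without acylating a tertiary alcohol; the internal enyne, the phenol and both stereocentres are untouched.

Step 10
Reactants: 17 (1S,5R)-1-acetyl-5-(TBS-oxy)-2-((TBS-oxy)methyl)-3-((E)-pent-3-en-1-yn-1-yl)cyclopent-2-en-1-yl 4-hydroxy-2-methoxy-6-methylbenzoate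
Product: 18 (1R,6R)-6-(TBS-oxy)-3-((TBS-oxy)methyl)-1-methyl-2-oxo-4-((E)-pent-3-en-1-yn-1-yl)cyclohex-3-en-1-yl 4-hydroxy-2-methoxy-6-methylbenzoate
Conditions: Sc(OTf)3 (10 mol%), 2,6-di-tert-butyl-4-methylpyridine (20 mol%), 4 Å MS, ClCH2CH2Cl, 40 °C
Reagents that add atoms: none
Why: Proposed new method: an acyl-transposing α-ketol ring expansion of an α-acyloxy ketone, in which Sc(OTf)3 binds the ketone oxygen and the ester group and holds C=O syn to the C1–O bond, the electron-rich 2,6-disubstituted aroyl group is released as an acylium/dioxolanylium–alkoxide ion pair, the ring carbon bearing OTBS migrates from the carbinol carbon to the acetyl carbon (the carbinol carbon becomes the conjugated ketone), and the new tertiary scandium alkoxide recaptures the acyl group; migration through the syn (cisoid) chelate, from a substrate whose ester oxygen is cis to OTBS, gives the ester oxygen cis to OTBS at the new centre (1R,6R), the driving force is the six-membered conjugated dienynone, and the closest known reaction types are the Lewis-acid α-ketol (acyloin) ring expansion of 1-acylcycloalkanols and 1,2-acyloxy shifts through dioxolanylium ions.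

Step 11
Reactants: 18 (1R,6R)-6-(TBS-oxy)-3-((TBS-oxy)methyl)-1-methyl-2-oxo-4-((E)-pent-3-en-1-yn-1-yl)cyclohex-3-en-1-yl 4-hydroxy-2-methoxy-6-methylbenzoate
Product: 21 (6R,7R)-6-hydroxy-7-methyl-8-oxo-3-((E)-prop-1-en-1-yl)-5,6,7,8-tetrahydro-1H-isochromen-7-yl 4-hydroxy-2-methoxy-6-methylbenzoate, via primary alcohol 19 (not isolated), via silyl pyran 20 (not isolated)
Conditions: Bu4NF (3 equiv), AcOH (3 equiv), THF, 0 °C → rt
Reagents that add atoms: none
Why: Buffered fluoride frees the primary alcohol, which closes by 6-endo-dig oxa-Michael addition at the alkyne carbon δ to the ketone (5-exo attack would be anti-Michael) to give the 2H-pyran, and the secondary silyl ether then falls; no stereocentre is touched and the hindered aroate resists acyl migration.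

## Compound list

1 | methyl acetoacetate | CC(=O)CC(=O)OC | starting material
2 | methyl 2,4-dihydroxy-6-methylbenzoate | COC(=O)c1c(C)cc(O)cc1O | intermediate
3 | methyl 2-hydroxy-6-methyl-4-(tosyloxy)benzoate | COC(=O)c1c(C)cc(OS(=O)(=O)c2ccc(C)cc2)cc1O | intermediate
4 | methyl 2-methoxy-6-methyl-4-(tosyloxy)benzoate | COC(=O)c1c(C)cc(OS(=O)(=O)c2ccc(C)cc2)cc1OC | intermediate
5 | 4-hydroxy-2-methoxy-6-methylbenzoic acid | COc1cc(O)cc(C)c1C(=O)O | intermediate
6 | (R)-4-((tert-butyldimethylsilyl)oxy)cyclopent-2-en-1-one | O=C1C=C[C@H](O[Si](C)(C)C(C)(C)C)C1 | starting material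
7 | formaldehyde | C=O | starting material
8 | (R)-4-((tert-butyldimethylsilyl)oxy)-2-(hydroxymethyl)cyclopent-2-en-1-one | O=C1C(CO)=C[C@H](O[Si](C)(C)C(C)(C)C)C1 | intermediate
9 | (R)-4-((tert-butyldimethylsilyl)oxy)-2-(((tert-butyldimethylsilyl)oxy)methyl)cyclopent-2-en-1-one | O=C1C(CO[Si](C)(C)C(C)(C)C)=C[C@H](O[Si](C)(C)C(C)(C)C)C1 | intermediate
10 | (E)-pent-3-en-1-yne | C#C/C=C/C | starting material
11 | lithium (E)-pent-3-en-1-yn-1-ide | [Li]C#C/C=C/C | intermediate
12 | (4R)-4-((tert-butyldimethylsilyl)oxy)-2-(((tert-butyldimethylsilyl)oxy)methyl)-1-((E)-pent-3-en-1-yn-1-yl)cyclopent-2-en-1-ol (C1 epimers) | C/C=C/C#CC1(O)C[C@@H](O[Si](C)(C)C(C)(C)C)C=C1CO[Si](C)(C)C(C)(C)C | intermediate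
13 | (R)-5-((tert-butyldimethylsilyl)oxy)-2-(((tert-butyldimethylsilyl)oxy)methyl)-3-((E)-pent-3-en-1-yn-1-yl)cyclopent-2-en-1-one | O=C1C(CO[Si](C)(C)C(C)(C)C)=C(C#C/C=C/C)C[C@H]1O[Si](C)(C)C(C)(C)C | intermediate
14 | ethynylmagnesium bromide | C#C[Mg]Br | starting material
15 | (1S,5R)-5-((tert-butyldimethylsilyl)oxy)-2-(((tert-butyldimethylsilyl)oxy)methyl)-1-ethynyl-3-((E)-pent-3-en-1-yn-1-yl)cyclopent-2-en-1-ol | C#C[C@]1(O)C(CO[Si](C)(C)C(C)(C)C)=C(C#C/C=C/C)C[C@H]1O[Si](C)(C)C(C)(C)C | intermediate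
16 | 1-((1S,5R)-5-((tert-butyldimethylsilyl)oxy)-2-(((tert-butyldimethylsilyl)oxy)methyl)-1-hydroxy-3-((E)-pent-3-en-1-yn-1-yl)cyclopent-2-en-1-yl)vinyl 4-hydroxy-2-methoxy-6-methylbenzoate | C=C(OC(=O)c2c(C)cc(O)cc2OC)[C@]1(O)C(CO[Si](C)(C)C(C)(C)C)=C(C#C/C=C/C)C[C@H]1O[Si](C)(C)C(C)(C)C | intermediate
17 | (1S,5R)-1-acetyl-5-((tert-butyldimethylsilyl)oxy)-2-(((tert-butyldimethylsilyl)oxy)methyl)-3-((E)-pent-3-en-1-yn-1-yl)cyclopent-2-en-1-yl 4-hydroxy-2-methoxy-6-methylbenzoate | CC(=O)[C@]1(OC(=O)c2c(C)cc(O)cc2OC)C(CO[Si](C)(C)C(C)(C)C)=C(C#C/C=C/C)C[C@H]1O[Si](C)(C)C(C)(C)C | intermediate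
18 | (1R,6R)-6-((tert-butyldimethylsilyl)oxy)-3-(((tert-butyldimethylsilyl)oxy)methyl)-1-methyl-2-oxo-4-((E)-pent-3-en-1-yn-1-yl)cyclohex-3-en-1-yl 4-hydroxy-2-methoxy-6-methylbenzoate | C/C=C/C#CC1=C(CO[Si](C)(C)C(C)(C)C)C(=O)[C@](C)(OC(=O)c2c(C)cc(O)cc2OC)[C@H](O[Si](C)(C)C(C)(C)C)C1 | intermediate
19 | (1R,6R)-6-((tert-butyldimethylsilyl)oxy)-3-(hydroxymethyl)-1-methyl-2-oxo-4-((E)-pent-3-en-1-yn-1-yl)cyclohex-3-en-1-yl 4-hydroxy-2-methoxy-6-methylbenzoate | C/C=C/C#CC1=C(CO)C(=O)[C@](C)(OC(=O)c2c(C)cc(O)cc2OC)[C@H](O[Si](C)(C)C(C)(C)C)C1 | intermediate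
20 | (6R,7R)-6-((tert-butyldimethylsilyl)oxy)-7-methyl-8-oxo-3-((E)-prop-1-en-1-yl)-5,6,7,8-tetrahydro-1H-isochromen-7-yl 4-hydroxy-2-methoxy-6-methylbenzoate | C/C=C/C1=CC2=C(CO1)C(=O)[C@](C)(OC(=O)c1c(C)cc(O)cc1OC)[C@H](O[Si](C)(C)C(C)(C)C)C2 | intermediate
21 | (6R,7R)-6-hydroxy-7-methyl-8-oxo-3-((E)-prop-1-en-1-yl)-5,6,7,8-tetrahydro-1H-isochromen-7-yl 4-hydroxy-2-methoxy-6-methylbenzoate | C/C=C/C1=CC2=C(CO1)C(=O)[C@](C)(OC(=O)c1c(C)cc(O)cc1OC)[C@H](O)C2 | target

## Step count and risks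

Total steps: 11. Longest linear sequence: 8 steps (6 to 21, steps 4–11); the acid branch (steps 1–3) joins at step 9.

The three steps most likely to fail:

**Step 9 (Ru hydro-acyloxylation).** The acid is 2,6-disubstituted, the substrate carries a second (internal) alkyne, and the acyl shift from the enol ester 16 to the tertiary oxygen may stall. The fallback sets out from 13 and comes back at 17. Acid 5 is silylated twice (TBSCl, imidazole) to tert-butyldimethylsilyl 4-((tert-butyldimethylsilyl)oxy)-2-methoxy-6-methylbenzoate F1, which (COCl)2 with catalytic DMF converts into 4-((tert-butyldimethylsilyl)oxy)-2-methoxy-6-methylbenzoyl chloride F2. Ethyl vinyl ether and t-BuLi give 1-ethoxyvinyllithium F3, which adds to 13 at −78 °C anti to the silyloxy group. The lithium alkoxide is acylated in the same flask by F2, kept cold to outrun silyl migration, to give the enol ether ester F4. Dilute aqueous oxalic acid hydrolyses the enol ether to the aryl-silylated acetyl ester F5, and KHF2 in MeOH removes only the phenolic silyl group to give 17.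

**Step 10 (proposed ring expansion).** Possible failures are no turnover, migration of the vinyl carbon instead of the silyloxy-bearing carbon, the C1 epimer through the anti conformer, loss of silyl groups, or leakage of the acylium to other nucleophiles. The fallback uses only known chemistry, sets out from 13 and comes back at 18. 1-Ethoxyvinyllithium F3 adds to 13 to give the enol ether carbinol F6, which aqueous oxalic acid hydrolyses to the free α-ketol F7. The established Lewis-acid α-ketol ring expansion of a 1-acylcycloalkanol (BF3·OEt2, CH2Cl2, 0 °C, syn chelated conformer) gives the ring-expanded hydroxy ketone F8. Its tertiary hydroxyl is acylated with the acid chloride F2 (AgOTf, 2,6-di-tert-butyl-4-methylpyridine, CH2Cl2) to the tris-silyl ester F9, and KHF2 in MeOH frees the phenol to give 18.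

**Step 11 (desilylation and pyran closure).** Possible failures are sluggish or 5-exo cyclisation (furan formation) and base-induced acyl migration to the C6 hydroxyl. The fallback sets out from 18 and comes back at 20. Diethylamine (EtOH, rt) adds 1,6 to the dienynone to give the dienaminone F10, which fixes the oxygen-accepting carbon. Bu4NF/AcOH then removes the primary silyl group to give the primary alcohol F11, whose hydroxyl displaces diethylamine at that carbon by 6-exo-trig addition–elimination to give 20; the same pot desilylates 20 to 21.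

## Further compounds

F1 | step 9 | tert-butyldimethylsilyl 4-((tert-butyldimethylsilyl)oxy)-2-methoxy-6-methylbenzoate | COc1cc(O[Si](C)(C)C(C)(C)C)cc(C)c1C(=O)O[Si](C)(C)C(C)(C)C
F2 | step 9 | 4-((tert-butyldimethylsilyl)oxy)-2-methoxy-6-methylbenzoyl chloride | COc1cc(O[Si](C)(C)C(C)(C)C)cc(C)c1C(Cl)=O
F3 | step 9 | 1-ethoxyvinyllithium | [Li]C(=C)OCC
F4 | step 9 | (1S,5R)-5-((tert-butyldimethylsilyl)oxy)-2-(((tert-butyldimethylsilyl)oxy)methyl)-1-(1-ethoxyvinyl)-3-((E)-pent-3-en-1-yn-1-yl)cyclopent-2-en-1-yl 4-((tert-butyldimethylsilyl)oxy)-2-methoxy-6-methylbenzoate | CCOC(=C)[C@]1(OC(=O)c2c(C)cc(O[Si](C)(C)C(C)(C)C)cc2OC)C(CO[Si](C)(C)C(C)(C)C)=C(C#C/C=C/C)C[C@H]1O[Si](C)(C)C(C)(C)C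
F5 | step 9 | (1S,5R)-1-acetyl-5-((tert-butyldimethylsilyl)oxy)-2-(((tert-butyldimethylsilyl)oxy)methyl)-3-((E)-pent-3-en-1-yn-1-yl)cyclopent-2-en-1-yl 4-((tert-butyldimethylsilyl)oxy)-2-methoxy-6-methylbenzoate | CC(=O)[C@]1(OC(=O)c2c(C)cc(O[Si](C)(C)C(C)(C)C)cc2OC)C(CO[Si](C)(C)C(C)(C)C)=C(C#C/C=C/C)C[C@H]1O[Si](C)(C)C(C)(C)C
F6 | step 10 | (1S,5R)-5-((tert-butyldimethylsilyl)oxy)-2-(((tert-butyldimethylsilyl)oxy)methyl)-1-(1-ethoxyvinyl)-3-((E)-pent-3-en-1-yn-1-yl)cyclopent-2-en-1-ol | CCOC(=C)[C@]1(O)C(CO[Si](C)(C)C(C)(C)C)=C(C#C/C=C/C)C[C@H]1O[Si](C)(C)C(C)(C)C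
F7 | step 10 | 1-((1S,5R)-5-((tert-butyldimethylsilyl)oxy)-2-(((tert-butyldimethylsilyl)oxy)methyl)-1-hydroxy-3-((E)-pent-3-en-1-yn-1-yl)cyclopent-2-en-1-yl)ethan-1-one | CC(=O)[C@]1(O)C(CO[Si](C)(C)C(C)(C)C)=C(C#C/C=C/C)C[C@H]1O[Si](C)(C)C(C)(C)C
F8 | step 10 | (5R,6R)-5-((tert-butyldimethylsilyl)oxy)-2-(((tert-butyldimethylsilyl)oxy)methyl)-6-hydroxy-6-methyl-3-((E)-pent-3-en-1-yn-1-yl)cyclohex-2-en-1-one | C/C=C/C#CC1=C(CO[Si](C)(C)C(C)(C)C)C(=O)[C@](C)(O)[C@H](O[Si](C)(C)C(C)(C)C)C1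
F9 | step 10 | (1R,6R)-6-((tert-butyldimethylsilyl)oxy)-3-(((tert-butyldimethylsilyl)oxy)methyl)-1-methyl-2-oxo-4-((E)-pent-3-en-1-yn-1-yl)cyclohex-3-en-1-yl 4-((tert-butyldimethylsilyl)oxy)-2-methoxy-6-methylbenzoate | C/C=C/C#CC1=C(CO[Si](C)(C)C(C)(C)C)C(=O)[C@](C)(OC(=O)c2c(C)cc(O[Si](C)(C)C(C)(C)C)cc2OC)[C@H](O[Si](C)(C)C(C)(C)C)C1
F10 | step 11 | (1R,6R)-6-((tert-butyldimethylsilyl)oxy)-3-(((tert-butyldimethylsilyl)oxy)methyl)-4-((3E)-2-(diethylamino)penta-1,3-dien-1-yl)-1-methyl-2-oxocyclohex-3-en-1-yl 4-hydroxy-2-methoxy-6-methylbenzoate | C/C=C/C(N(CC)CC)=CC1=C(CO[Si](C)(C)C(C)(C)C)C(=O)[C@](C)(OC(=O)c2c(C)cc(O)cc2OC)[C@H](O[Si](C)(C)C(C)(C)C)C1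
F11 | step 11 | (1R,6R)-6-((tert-butyldimethylsilyl)oxy)-4-((3E)-2-(diethylamino)penta-1,3-dien-1-yl)-3-(hydroxymethyl)-1-methyl-2-oxocyclohex-3-en-1-yl 4-hydroxy-2-methoxy-6-methylbenzoate | C/C=C/C(N(CC)CC)=CC1=C(CO)C(=O)[C@](C)(OC(=O)c2c(C)cc(O)cc2OC)[C@H](O[Si](C)(C)C(C)(C)C)C1
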